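## Retrosynthetic overview

- The free C5–OH is unmasked last from a tosylate. The tosylate keeps the benzo ring electron-poor during the cationic key step and serves as the bulky peri group next to C4.
- Key disconnection: the pyran ring is opened at C3–C4 and O1–C2. This gives an o-quinone methide (from a racemic diaryl carbinol) and allyltrimethylsilane, a propene whose activating silyl group is lost in the same operation. The step is stereoconvergent and sets both stereocentres.
- Enabling feature: C4 is a doubly benzylic methine. On the benzo ring it lies ortho to the ring oxygen (C4–C4a–C8a–O1, a free phenol in the precursor); through the naphthalene ring it lies para to the C4′ methoxy group. The carbinol therefore ionises readily to the O1=C8a–C4a=C4 heterodiene, and the C5 oxygen peri to C4 steers the 2,4-trans closure.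
- The carbinol comes from the Grignard reagent of 4-bromo-1,8-dimethoxynaphthalene and mono-tosylated 2,6-dihydroxybenzaldehyde.
- Ring order: the naphthalene and benzene rings are bought; the pyran ring is the only ring made, in the key step.

Key step: step 4

Remark: the target is read as the 2,4-trans chroman, (2R,4S). Which antipode of the chiral acid gives the (4S) series cannot be predicted with confidence and is to be fixed in the first screen.

## Route

Step 1
Reactants: 1 1,8-dimethoxynaphthalene
Product: 2 4-bromo-1,8-dimethoxynaphthalene
Conditions: NBS (1.0 equiv), MeCN, 0 °C → rt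
Reagents that add atoms: N-bromosuccinimide, O=C1CCC(=O)N1Br
Why: Electrophilic aromatic bromination; C4, para to a methoxy group, is the most activated and least hindered position, and one equivalent of NBS should stop at the monobromide.

Step 2
Reactants: 3 2,6-dihydroxybenzaldehyde
Product: 4 2-formyl-3-hydroxyphenyl 4-methylbenzenesulfonate
Conditions: TsCl (1.0 equiv), K2CO3 (1.05 equiv), acetone, 0 °C → rt
Reagents that add atoms: 4-toluenesulfonyl chloride, Cc1ccc(S(=O)(=O)Cl)cc1
Why: Sulfonylation of a phenol; after the first tosylation the remaining O–H is held in a hydrogen bond to the aldehyde on a more electron-poor ring, so mono-tosylation should prevail, and the tosylate is chosen because it survives Grignard reagents and acid and deactivates the benzo ring toward Friedel–Crafts attack in step 4.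

Step 3
Reactants: 2 4-bromo-1,8-dimethoxynaphthalene; 4 2-formyl-3-hydroxyphenyl 4-methylbenzenesulfonate
Product: 6 rac-2-[(4,5-dimethoxynaphthalen-1-yl)(hydroxy)methyl]-3-hydroxyphenyl 4-methylbenzenesulfonate, via Grignard reagent 5 (not isolated)
Conditions: (i) 2 (2.3 equiv), Mg, THF, 45 °C; (ii) 4, THF, −78 → −20 °C; pH 7 buffer
Reagents that add atoms: none
Why: Grignard addition to an aldehyde; the first equivalent of 5 removes the phenol proton (returning 1) and the second adds to the magnesium-chelated formyl group at low temperature, where an aryl tosylate is inert to aryl Grignard reagents, and the new carbinol centre may be racemic because step 4 erases it.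

Step 4
Reactants: 6 rac-2-[(4,5-dimethoxynaphthalen-1-yl)(hydroxy)methyl]-3-hydroxyphenyl 4-methylbenzenesulfonate; 7 allyltrimethylsilane
Product: 10 (2R,4S)-4-(4,5-dimethoxynaphthalen-1-yl)-2-methyl-3,4-dihydro-2H-chromen-5-yl 4-methylbenzenesulfonate, via o-quinone methide 8 (not isolated), via homoallyl phenol 9 (not isolated)
Conditions: confined chiral IDPi Brønsted acid (5 mol %), 7 (1.5 equiv), PhMe, no drying agent, −40 °C; then 60 °C in the same flask
Reagents that add atoms: none
Why: Proposed new method: the chiral acid ionises racemic 6 to the planar o-quinone methide 8, held in the catalyst pocket as a hydrogen-bonded ion pair, so the carbinol centre is erased and both enantiomers of 6 converge; 7 adds through its terminal CH2 to one face of C4 (Hosomi–Sakurai mode, β-silyl cation, the silyl group leaving to the water released on ionisation) to give 9, and on warming the same acid adds the phenol O–H across the new terminal alkene to close the pyran ring. Closest known reaction types: chiral Brønsted acid-catalysed additions and [4+2] cycloadditions of π-nucleophiles to o-quinone methides generated in situ from o-hydroxybenzhydrols, acid-mediated allylation of benzhydryl cations by allylsilanes, and Brønsted acid-catalysed intramolecular hydroalkoxylation of unactivated terminal alkenes; merging them in one enantioselective operation, with an allylsilane as a traceless propene, is the new element. The pyran ring closes 6-exo-trig, O1 attacking C2 of the protonated alkene in the Markovnikov sense. C4 is set by the catalyst, which selects the enantioface of 8; C2 is set by the substrate, since in the chair-like closure the naphthyl group at C4 must sit pseudo-axial to avoid the peri (allylic 1,3) clash with the C5 tosyloxy group and the forming methyl group takes the pseudo-equatorial site on the opposite face, which is the 2,4-trans, (2R,4S) arrangement. The step needs C-allylation to outrun Friedel–Crafts capture of the cation by an arene, which the electron-withdrawing tosylate on the benzo ring and the peri-shielded C8′ of the naphthalene should secure, and it needs O- rather than C-closure at C2, which the concerted proton shuttle through the adjacent phenol should favour.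

Step 5
Reactants: 10 (2R,4S)-4-(4,5-dimethoxynaphthalen-1-yl)-2-methyl-3,4-dihydro-2H-chromen-5-yl 4-methylbenzenesulfonate
Product: 11 (2R,4S)-4-(4,5-dimethoxynaphthalen-1-yl)-2-methyl-3,4-dihydro-2H-chromen-5-ol (cladonaphchrom A)
Conditions: KOH, MeOH/THF, 60 °C; then aq. HCl to pH 5
Reagents that add atoms: none
Why: Alkaline hydrolysis of an aryl sulfonate by attack of hydroxide at sulfur (S–O cleavage), which leaves the ring ether, the methoxy groups and both stereocentres, neither of which is acidic or ionisable under base, untouched.

## Compound list

1 | 1,8-dimethoxynaphthalene | COc1cccc2cccc(OC)c12 | starting material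
2 | 4-bromo-1,8-dimethoxynaphthalene | COc1cccc2c(Br)ccc(OC)c12 | intermediate
3 | 2,6-dihydroxybenzaldehyde | O=Cc1c(O)cccc1O | starting material
4 | 2-formyl-3-hydroxyphenyl 4-methylbenzenesulfonate | O=Cc1c(O)cccc1OS(=O)(=O)c1ccc(C)cc1 | intermediate
5 | (4,5-dimethoxynaphthalen-1-yl)magnesium bromide | COc1cccc2c([Mg]Br)ccc(OC)c12 | intermediate
6 | rac-2-[(4,5-dimethoxynaphthalen-1-yl)(hydroxy)methyl]-3-hydroxyphenyl 4-methylbenzenesulfonate (racemic) | COc1cccc2c(C(O)c3c(O)cccc3OS(=O)(=O)c3ccc(C)cc3)ccc(OC)c12 | intermediate
7 | allyltrimethylsilane | C=CC[Si](C)(C)C | starting material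
8 | 6-[(4,5-dimethoxynaphthalen-1-yl)methylidene]-5-oxocyclohexa-1,3-dien-1-yl 4-methylbenzenesulfonate (o-quinone methide, alkene geometry not defined) | COc1cccc2c(C=C3C(=O)C=CC=C3OS(=O)(=O)c3ccc(C)cc3)ccc(OC)c12 | intermediate
9 | 2-[(1S)-1-(4,5-dimethoxynaphthalen-1-yl)but-3-en-1-yl]-3-hydroxyphenyl 4-methylbenzenesulfonate | COc1cccc2c([C@H](CC=C)c3c(O)cccc3OS(=O)(=O)c3ccc(C)cc3)ccc(OC)c12 | intermediate
10 | (2R,4S)-4-(4,5-dimethoxynaphthalen-1-yl)-2-methyl-3,4-dihydro-2H-chromen-5-yl 4-methylbenzenesulfonate | COc1cccc2c([C@@H]3C[C@@H](C)Oc4cccc(OS(=O)(=O)c5ccc(C)cc5)c43)ccc(OC)c12 | intermediate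
11 | (2R,4S)-4-(4,5-dimethoxynaphthalen-1-yl)-2-methyl-3,4-dihydro-2H-chromen-5-ol (cladonaphchrom A) | COc1cccc2c([C@@H]3C[C@@H](C)Oc4cccc(O)c43)ccc(OC)c12 | target

## Step count and risks

Total step count: 5. Longest linear sequence: 4 steps (1 → 2 → 6 → 10 → 11, or 3 → 4 → 6 → 10 → 11).

Steps most likely to fail:

1. Step 4 (proposed new method). The allyl transfer may show low facial discrimination, because the allylsilane offers the catalyst no hydrogen-bond contact. After allylation the closure may stall, or the developing C2 cation may be captured by C8′ of the naphthalene instead of O1. The closure may also be less trans-selective than the conformational argument suggests. Fallback (known chemistry, sets out from 6, returns at 10): Hosomi–Sakurai allylation of 6 with 7 under catalytic Bi(OTf)3 in CH2Cl2 at −40 °C should give the racemic homoallyl phenol F1. Preparative SFC on a chiral stationary phase should separate the wanted (S)-enantiomer 9 from the (R)-enantiomer F2, which is discarded. Compound 9 is then closed to 10 by cobalt(salen)-catalysed hydrogen-atom-transfer hydroalkoxylation (silane, N-fluoropyridinium oxidant; Mukaiyama-type radical–polar crossover). This avoids hot strong acid and a free C2 cation, and the same peri bias should favour the trans isomer.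

2. Step 3. The tosyl group may migrate from the phenol oxygen to the neighbouring magnesium alkoxide, or the carbinol may ionise during work-up or chromatography. Fallback (sets out from 3, uses Grignard reagent 5, returns at 6): addition of 5 (3.3 equiv) to unprotected 3, with no sulfonate present, should give the triol F3. One of its two equivalent phenols is then tosylated (TsCl 1.0 equiv, K2CO3, acetone, 0 °C), the phenol reacting ahead of the secondary alcohol, to give 6.

3. Step 2. Over-sulfonylation may give a statistical mixture of mono- and bis-tosylate. Fallback (sets out from 3, returns at 4): exhaustive tosylation (TsCl 2.2 equiv, Et3N, CH2Cl2) should give the bis-tosylate F4. One equivalent of LiOH in THF/water at 0 °C should then remove a single tosyl group, because the aldehyde-chelated phenoxide formed first makes loss of the second sulfonate much slower; this gives 4.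

## Further compounds

F1 | step 4 | rac-2-[1-(4,5-dimethoxynaphthalen-1-yl)but-3-en-1-yl]-3-hydroxyphenyl 4-methylbenzenesulfonate (racemic homoallyl phenol) | COc1cccc2c(C(CC=C)c3c(O)cccc3OS(=O)(=O)c3ccc(C)cc3)ccc(OC)c12
F2 | step 4 | 2-[(1R)-1-(4,5-dimethoxynaphthalen-1-yl)but-3-en-1-yl]-3-hydroxyphenyl 4-methylbenzenesulfonate ((R)-enantiomer) | COc1cccc2c([C@@H](CC=C)c3c(O)cccc3OS(=O)(=O)c3ccc(C)cc3)ccc(OC)c12
F3 | step 3 | rac-2-[(4,5-dimethoxynaphthalen-1-yl)(hydroxy)methyl]benzene-1,3-diol (triol) | COc1cccc2c(C(O)c3c(O)cccc3O)ccc(OC)c12
F4 | step 2 | 2-formyl-1,3-phenylene bis(4-methylbenzenesulfonate) (bis-tosylate) | O=Cc1c(OS(=O)(=O)c2ccc(C)cc2)cccc1OS(=O)(=O)c1ccc(C)cc1
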